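## The problem

The target (14) is the 3-acetoxy-3-methylbutanoate ester of (R)-shikonin (10): ring A (C4a, C5 to C8, C8a) carries the two phenolic hydroxyls, ring B (C1 to C4) is the quinone, and a 4-methylpent-3-enyl chain at C2 bears the ester oxygen on its first carbon, C1', the only stereocentre (R). Both rings can be bought together as naphthazarin (1), so the skeletal task is a single bond, C2–C1', and since no second stereocentre exists to relay from, C1' has to be set by a reagent or catalyst. The nucleus is redox-active and tautomerises between its two rings, and its C5 and C8 oxygens can only be masked by groups that leave under conditions far milder than Lewis-acid ether cleavage. The side chain is fragile: the trisubstituted alkene captures the C1' oxygen under strong acid, and the C1'–O bond ionises once ring B takes on aromatic character. The six-carbon aldehyde (7) from which the chain is most directly drawn is β,γ-unsaturated and slips into conjugation with base. The acyl group holds a tertiary acetate β to the ester carbonyl, which base removes by E1cB elimination, so the esterification belongs at the very end. The enabling feature is that C2 is the alpha carbon of the enone C1(=O)–C2=C3 and C1' is a secondary carbinol attached to it, which is the Morita–Baylis–Hillman array. If C4 is masked as a ketal, ring B has exactly one enone, and because ring A is symmetrically substituted, C2 and C3 become equivalent again on unmasking.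

## Retrosynthesis

**Ester bond, 14 to 10 and 13.** The acyl C–O bond at the C1' oxygen is cut first, giving shikonin (10) and 3-acetoxy-3-methylbutanoic acid (13). Carrying the ester through earlier steps would expose its tertiary acetate to nucleophiles and base. In 10 the phenols are tied up in hydrogen bonds to the quinone carbonyls, so a carbodiimide esterification should find the side-chain hydroxyl. The forward step must leave the C1'–O bond intact (retention) and avoid strong base.

**Acetate of the acid, 13 to 11.** The O-acetyl bond of 13 is cut to give commercial 3-hydroxy-3-methylbutanoic acid (11). The forward acetylation runs through mixed anhydride 12 and must be done without base for the reason above.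

**Unmasking, 10 to 8.** No skeletal bond is cut: the C4 carbonyl and the two phenols of 10 are traced back to the dimethyl ketal and the two methoxymethyl ethers of 8. Methyl ethers at C5 and C8 were rejected because their cleavage needs Lewis acids or oxidants that the side chain does not survive. Three acetal-type masks come off in one dilute-acid operation, through quinone 9. The forward step asks only that hydrolysis outrun ionisation at C1' and cyclisation onto the alkene.

**Key disconnection, 8 to 5 and 7.** The C2–C1' bond is cut, giving quinone monoketal 5 and 4-methylpent-3-enal (7). Two neighbouring cuts were weighed: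
- Cutting C1'–C2' would call for prenylation of a 2-formyl derivative. Prenyl metals add through their substituted terminus, which gives the branched isomer.
- Adding a metalated tetra-alkoxynaphthalene to 7 forms the same bond but gives a racemic carbinol on an electron-rich arene. That carbinol must then be oxidised, reduced asymmetrically and unmasked oxidatively.

The enone α-hydroxyalkylation instead makes the bond and the stereocentre in one catalytic step, with ring B already at the quinone oxidation level. Compound 5 is achiral and three steps from 1; 7 is one step from an alcohol. The forward reaction must distinguish the two faces of the aldehyde. Site selectivity is built in, since 5 has one enone.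

**Ketal, 5 to 4.** The second C4–O bond of the ketal is cut, leading to para-methoxynaphthol 4. Oxidative dearomatisation with trapping by the alcohol solvent is the standard entry to quinone monoketals. A dimethyl ketal is chosen because it adds no stereocentre.

**Ring B oxygens, 4 to 2 to 1.** The O–methyl bond of 4 is cut to give hydroquinone 3, the reduction product of quinone 2. Compound 2 is the bis(methoxymethyl) ether of 1. The forward sequence needs a monomethylation of two equivalent hydroxyls, which is the least elegant operation of the route and is run with a deficit of methylating agent and recycling.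

**Aldehyde, 7 to 6.** The aldehyde is traced to commercial 4-methylpent-3-en-1-ol (6). The oxidation must be neutral enough to leave the β,γ double bond where it is.

## Roads not taken

**Alternative 1:** Ring B is built rather than bought. The cut removes C4–C3, C2–C1 and C1–C8a. In the forward direction, pentacarbonyl{[2,5-bis(methoxymethoxy)phenyl](methoxy)methylidene}chromium (A1) and the propargylic silyl ether (R)-tert-butyldimethyl[(6-methylhept-5-en-1-yn-3-yl)oxy]silane (A2) combine in a Dötz benzannulation with insertion of one CO ligand. The product is 2-[(1R)-1-(tert-butyldimethylsilyloxy)-4-methylpent-3-enyl]-4-methoxy-5,8-bis(methoxymethoxy)naphthalen-1-ol (A3).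
- Merits: the reaction class is established for aryl(alkoxy)carbene complexes and terminal alkynes. The larger alkyne substituent ends up beside the new phenol. A3 is a para-methoxynaphthol one mild oxidation from the quinone, so the C1/C4 differentiation that costs the chosen route step 2 comes for free. The stereocentre is imported from A2, for which asymmetric alkynylation of 7 or asymmetric reduction of an ynone is dependable.
- Weak points: A1 needs stoichiometric Cr(CO)6 and an aryllithium. Its ortho methoxymethoxy group can chelate the metal after CO loss and divert the annulation. A2 costs three or four steps and still starts from labile aldehyde 7. After the annulation, oxidation, desilylation, acetal removal and acylation remain, so the count is roughly twelve steps against eight.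
- Comparison: in certainty of the key step this road is better, because its central reaction is known on this substrate class and the chosen one is not. The chosen plan sets against it a catalytic, metal-free step that forms bond and stereocentre together, a shorter sequence, and a fallback made of known reactions.

**Alternative 2:** The cut is C4a–C4 and C8a–C1, the two bonds joining ring A to ring B. In the forward direction, CsF releases 3,6-bis(methoxymethoxy)benzyne from 3,6-bis(methoxymethoxy)-2-(trimethylsilyl)phenyl trifluoromethanesulfonate (A4). The aryne adds across the α carbons of (R)-tert-butyl{[1-(furan-3-yl)-4-methylpent-3-enyl]oxy}dimethylsilane (A5). The product is 2-[(1R)-1-(tert-butyldimethylsilyloxy)-4-methylpent-3-enyl]-5,8-bis(methoxymethoxy)-1,4-epoxy-1,4-dihydronaphthalene (A6), as a mixture of bridgehead diastereomers.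
- Merits: the aryne is symmetric, so there is no regiochemical question. The conditions are mild, the step is convergent, and aryne–furan cycloaddition is textbook chemistry, more certain than the chosen key step.
- Weak points: A6 is at the wrong oxidation level. The bridge supplies only one of the two ring B oxygens. The bicycle must be opened to a naphthol with acid, which threatens the acetals and the benzylic silyl ether. The naphthol must then be oxidised to the quinone in the presence of the trisubstituted alkene. A4 needs four or five steps. A5 cannot come from prenylation of furan-3-carbaldehyde, which would give the branched isomer, so it needs its own carbinol synthesis. The total is near thirteen steps.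
- Comparison: this road wins on reliability of the ring-forming step. The chosen plan never leaves the quinone oxidation level once the stereocentre exists and is about five steps shorter.

**Alternative 3:** The cut is C2'–C3' in the side chain, with ring A annulated last. The forward key step joins two partners. The first is the redox-active ester 1,3-dioxoisoindolin-2-yl (3R)-3-(tert-butyldimethylsilyloxy)-3-(2,5-dimethoxyphenyl)propanoate (A7). The second is the vinyl bromide 1-bromo-2-methylprop-1-ene (A8). Ester A7 is reduced at the cathode with NiCl2·glyme and 2,2'-bipyridine and loses CO2, and the primary C2' radical so formed is coupled with bromide A8. The product is (R)-tert-butyl[1-(2,5-dimethoxyphenyl)-4-methylpent-3-enyloxy]dimethylsilane (A9).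
- Merits: aldehyde 7 is avoided altogether, and A8 is a cheap commercial bromide. The stereocentre of A7 would come from Noyori hydrogenation of a β-keto ester, which is more secure than any new asymmetric reaction, and here this road is better than the chosen one. Decarboxylative alkenylation of primary redox-active esters such as A7 is a known class.
- Weak points: the alkylnickel intermediate formed from A7 carries a β-silyloxy group and can collapse by β-oxygen elimination to a styrene before it meets A8. More seriously, the key step makes the least strategic bond. After A9 the arene must be oxidised to a benzoquinone, ring A built by Diels–Alder reaction with a 1,4-dioxygenated diene, and the adduct dehydrogenated to the naphthazarin. All of this happens on a compound that already holds the benzylic stereocentre and the alkene, and the sequence is well beyond thirteen steps.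
- Comparison: the chosen plan buys the complete nucleus and spends its one uncertain step on the only bond that matters.

Key step: step 5

Assumption: the binaphthol acid meant in step 5 is whichever enantiomer delivers 8. The sense of induction on a quinone monoketal has to be established on the first adduct (sign of rotation of 10).

## Route

Step 1
Reactants: 1 naphthazarin (5,8-dihydroxynaphthalene-1,4-dione)
Product: 2 5,8-bis(methoxymethoxy)naphthalene-1,4-dione
Conditions: MOMCl (4 equiv), iPr2NEt (5 equiv), CH2Cl2, 0 °C → reflux
Reagents that add atoms: chloromethyl methyl ether, COCCl
Why: Williamson-type O-alkylation of the two acidic peri hydroxyls by a very reactive oxocarbenium-type electrophile; the hindered amine deprotonates without adding to the quinone, and either tautomer of 1 leads to the same symmetric diether.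

Step 2
Reactants: 2 5,8-bis(methoxymethoxy)naphthalene-1,4-dione
Product: 4 4-methoxy-5,8-bis(methoxymethoxy)naphthalen-1-ol, via 5,8-bis(methoxymethoxy)naphthalene-1,4-diol 3 (not isolated)
Conditions: Na2S2O4, EtOAc/H2O, rt, Ar; organic phase dried and concentrated; then K2CO3, Me2SO4 (0.7 equiv), acetone, 0 °C → rt, Ar
Reagents that add atoms: dimethyl sulfate, COS(=O)(=O)OC
Why: Dithionite reduction gives hydroquinone 3, and Williamson methylation with a deficit of Me2SO4 keeps the dimethyl ether low; unreacted 3 returns to 2 in air on work-up and is recycled. The methoxymethyl ethers are inert to reductant and base.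

Step 3
Reactants: 4 4-methoxy-5,8-bis(methoxymethoxy)naphthalen-1-ol
Product: 5 4,4-dimethoxy-5,8-bis(methoxymethoxy)naphthalen-1(4H)-one
Conditions: PhI(OAc)2 (1.1 equiv), MeOH, 0 °C; NaHCO3 quench
Reagents that add atoms: methanol, CO
Why: Oxidative dearomatisation of a para-methoxyphenol by a trivalent iodine reagent: the aryloxyiodane loses PhI and the cation stabilised by the C4 methoxy group is trapped by methanol at C4, the standard route to quinone monoketals. The ring A oxygens are ethers, not phenols, and are not oxidised.

Step 4
Reactants: 6 4-methylpent-3-en-1-ol
Product: 7 4-methylpent-3-enal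
Conditions: Dess–Martin periodinane, CH2Cl2, 0 °C → rt; cold NaHCO3/Na2S2O3 wash; solution concentrated cold and used at once
Reagents that add atoms: none
Why: Dess–Martin oxidation stops at the aldehyde under nearly neutral conditions, which the β,γ-unsaturated aldehyde needs if its double bond is to stay out of conjugation; the product is used without distillation.

Step 5
Reactants: 5 4,4-dimethoxy-5,8-bis(methoxymethoxy)naphthalen-1(4H)-one; 7 4-methylpent-3-enal
Product: 8 2-[(1R)-1-hydroxy-4-methylpent-3-enyl]-4,4-dimethoxy-5,8-bis(methoxymethoxy)naphthalen-1(4H)-one
Conditions: 7 in threefold excess, PEt3 (50 mol %), 3,3'-bis[3,5-bis(trifluoromethyl)phenyl]-5,5',6,6',7,7',8,8'-octahydro-1,1'-bi-2-naphthol (10 mol %) of the enantiomeric series that gives the R carbinol, THF, −10 °C, Ar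
Reagents that add atoms: none
Why: Proposed new method: PEt3 adds reversibly to C3 of the single enone of 5, the C1–C2 enolate of the phosphonium zwitterion is hydrogen-bonded to the chiral binaphthol, and this chiral ion pair adds through C2 to the carbonyl of 7; proton transfer from C2, shuttled by the diol, and E1cB loss of PEt3 then restore the C2–C3 double bond and return the phosphine to the cycle. The closest known reaction type is the phosphine and chiral Brønsted acid co-catalysed asymmetric Morita–Baylis–Hillman reaction of cyclohex-2-enone with unbranched aliphatic aldehydes, and the known readiness of quinone monoketals to accept nucleophiles at the carbon beside the ketal (amine-mediated alpha-iodination, conjugate additions) argues that the C4 substituents will not block the first step. No ring is closed. The one new stereocentre, C1', is set under catalyst control: the diol-bound enolate must attack the si face of the aldehyde to give the R carbinol. The step needs only enantiofacial selectivity, because site selectivity is fixed by the single enone of 5 and the ketal and methoxymethyl ethers are inert to a tertiary phosphine and a phenol-type acid. The aldehyde is freshly made, used in excess and kept at −10 °C so that the weakly basic zwitterion does not move its β,γ double bond into conjugation.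

Step 6
Reactants: 8 2-[(1R)-1-hydroxy-4-methylpent-3-enyl]-4,4-dimethoxy-5,8-bis(methoxymethoxy)naphthalen-1(4H)-one
Product: 10 shikonin, via shikonin 5,8-bis(methoxymethyl) ether 9 (not isolated)
Conditions: 3 M aq HCl, THF, 0 °C → rt, Ar
Reagents that add atoms: water, O
Why: Acid-catalysed acetal hydrolysis: the dimethyl ketal goes first to quinone 9, then the two methoxymethyl ethers, which are assisted by the peri carbonyl groups. C1' sits on an electron-poor quinone carbon and its C–O bond is not expected to ionise in dilute acid at room temperature, so the R configuration is kept.

Step 7
Reactants: 11 3-hydroxy-3-methylbutanoic acid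
Product: 13 3-acetoxy-3-methylbutanoic acid, via acetic 3-acetoxy-3-methylbutanoic anhydride 12 (not isolated)
Conditions: AcCl (neat, excess), 0 °C → rt; evaporation; then H2O/THF, rt
Reagents that add atoms: acetyl chloride, CC(=O)Cl
Why: Acetylation of a tertiary alcohol by neat acyl chloride under base-free conditions, which avoids E1cB loss of the new acetate; the carboxyl group is carried as mixed anhydride 12, which water cleaves at the less hindered acetyl carbonyl on work-up.

Step 8
Reactants: 10 shikonin; 13 3-acetoxy-3-methylbutanoic acid
Product: 14 (1R)-1-(5,8-dihydroxy-1,4-dioxo-1,4-dihydronaphthalen-2-yl)-4-methylpent-3-enyl 3-acetoxy-3-methylbutanoate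
Conditions: 13 (1.5 equiv), DCC (1.5 equiv), DMAP (0.2 equiv), CH2Cl2, 0 °C → rt, Ar
Reagents that add atoms: none
Why: Steglich esterification; the two phenols are locked in hydrogen bonds to the quinone carbonyls and are much less nucleophilic than the side-chain hydroxyl, so the carbinol is acylated selectively. The C1'–O bond is not broken, so the configuration is retained, and catalytic DMAP at low temperature limits elimination of acetic acid from the activated acid.

## Compound list

1 | naphthazarin (5,8-dihydroxynaphthalene-1,4-dione) | O=C1C=CC(=O)c2c(O)ccc(O)c12 | starting material
2 | 5,8-bis(methoxymethoxy)naphthalene-1,4-dione | COCOc1ccc(OCOC)c2c1C(=O)C=CC2=O | intermediate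
3 | 5,8-bis(methoxymethoxy)naphthalene-1,4-diol | COCOc1ccc(OCOC)c2c(O)ccc(O)c12 | intermediate (not isolated)
4 | 4-methoxy-5,8-bis(methoxymethoxy)naphthalen-1-ol | COCOc1ccc(OCOC)c2c(O)ccc(OC)c12 | intermediate
5 | 4,4-dimethoxy-5,8-bis(methoxymethoxy)naphthalen-1(4H)-one | COCOc1ccc(OCOC)c2c1C(=O)C=CC2(OC)OC | intermediate
6 | 4-methylpent-3-en-1-ol | CC(C)=CCCO | starting material
7 | 4-methylpent-3-enal | CC(C)=CCC=O | intermediate
8 | 2-[(1R)-1-hydroxy-4-methylpent-3-enyl]-4,4-dimethoxy-5,8-bis(methoxymethoxy)naphthalen-1(4H)-one | CC(C)=CC[C@@H](O)C1=CC(OC)(OC)c2c(OCOC)ccc(OCOC)c2C1=O | intermediate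
9 | 2-[(1R)-1-hydroxy-4-methylpent-3-enyl]-5,8-bis(methoxymethoxy)naphthalene-1,4-dione (shikonin 5,8-bis(methoxymethyl) ether) | CC(C)=CC[C@@H](O)C1=CC(=O)c2c(OCOC)ccc(OCOC)c2C1=O | intermediate (not isolated)
10 | shikonin, 5,8-dihydroxy-2-[(1R)-1-hydroxy-4-methylpent-3-enyl]naphthalene-1,4-dione | CC(C)=CC[C@@H](O)C1=CC(=O)c2c(O)ccc(O)c2C1=O | intermediate
11 | 3-hydroxy-3-methylbutanoic acid | CC(C)(O)CC(=O)O | starting material
12 | acetic 3-acetoxy-3-methylbutanoic anhydride | CC(=O)OC(C)(C)CC(=O)OC(C)=O | intermediate (not isolated)
13 | 3-acetoxy-3-methylbutanoic acid | CC(=O)OC(C)(C)CC(=O)O | intermediate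
14 | (1R)-1-(5,8-dihydroxy-1,4-dioxo-1,4-dihydronaphthalen-2-yl)-4-methylpent-3-enyl 3-acetoxy-3-methylbutanoate | CC(=O)OC(C)(C)CC(=O)O[C@H](CC=C(C)C)C1=CC(=O)c2c(O)ccc(O)c2C1=O | target

## Step count and risks

Total: 8 steps. Longest linear sequence: 6 steps (1, 2, 3, 5, 6, 8, from naphthazarin). Steps 4 and 7 are one-step side branches.

**Step 5 (key step, new reactivity).**
- Risk: the phosphine may not engage C3 productively, since that carbon is flanked by the fully substituted ketal carbon.
- Risk: the C3 phosphonium adduct may be diverted after proton shuffling by loss of methanol from C4 and aromatisation, which would take the phosphine out of the catalytic cycle irreversibly.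
- Risk: the aldehyde double bond may shift into conjugation.
- Risk: facial selectivity may be poor, because the peri methoxymethoxy oxygen at C8 can compete with the enolate for the hydrogen bond of the chiral acid.
- Fallback, from 5 to 8: amine-mediated alpha-iodination (I2, pyridine, CH2Cl2), known for quinone monoketals, gives 2-iodo-4,4-dimethoxy-5,8-bis(methoxymethoxy)naphthalen-1(4H)-one F1. A Nozaki–Hiyama–Kishi coupling of F1 with 7 then forms the same C2–C1' bond. It uses CrCl2 (divalent chromium) with catalytic NiCl2 and a chiral sulfonamide–oxazoline ligand in THF, and the ligand enantiomer is chosen for the R carbinol. The route is rejoined at 8.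

**Step 6.**
- Risk: the side chain may be damaged before the second methoxymethyl ether has gone. Once a phenol is free, the tautomer with an aromatic ring B lets the C1'–O bond ionise (erosion of configuration). The free C1' hydroxyl can also add to the protonated alkene (ring closure to a tetrahydrofuran).
- Fallback, from 8 to 14: 8 is first acylated with 13 under the conditions of step 8 to give (1R)-1-[4,4-dimethoxy-5,8-bis(methoxymethoxy)-1-oxo-1,4-dihydronaphthalen-2-yl]-4-methylpent-3-enyl 3-acetoxy-3-methylbutanoate F2, which has no free hydroxyl to cyclise. The same dilute acid then removes ketal and methoxymethyl ethers and gives 14 directly.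

**Step 2.**
- Risk: over-methylation and air oxidation of the electron-rich hydroquinone. The two hydroxyls are equivalent and the monoether is as reactive as the diol, so material is lost to the diether unless conversion is kept low.
- Fallback, from 2 to 4: heating 2 with trimethyl phosphite in toluene methylates one quinone oxygen and phosphorylates the other in a single, non-statistical event. This gives dimethyl 4-methoxy-5,8-bis(methoxymethoxy)naphthalen-1-yl phosphate F3. KOH in aqueous methanol cleaves the aryl–phosphate bond and returns the route to 4.

**Step 8.**
- Risk: competing acylation of a phenolic hydroxyl.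
- Risk: rearrangement of the O-acylisourea to the N-acylurea if the hindered carbinol reacts slowly.
- Risk: base-induced elimination of acetic acid from the activated acid.
- Fallback, from 9 to 14: 9 is isolated by stopping step 6 once the ketal has gone (dilute oxalic acid, wet THF). Its only hydroxyl is acylated with excess 13 (DCC, catalytic DMAP) to give (1R)-1-[5,8-bis(methoxymethoxy)-1,4-dioxo-1,4-dihydronaphthalen-2-yl]-4-methylpent-3-enyl 3-acetoxy-3-methylbutanoate F4. Aqueous HCl in THF then frees the two phenols and gives 14.

## Further compounds

F1 | step 5 | 2-iodo-4,4-dimethoxy-5,8-bis(methoxymethoxy)naphthalen-1(4H)-one | COCOc1ccc(OCOC)c2c1C(=O)C(I)=CC2(OC)OC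
F2 | step 6 | (1R)-1-[4,4-dimethoxy-5,8-bis(methoxymethoxy)-1-oxo-1,4-dihydronaphthalen-2-yl]-4-methylpent-3-enyl 3-acetoxy-3-methylbutanoate | CC(=O)OC(C)(C)CC(=O)O[C@H](CC=C(C)C)C1=CC(OC)(OC)c2c(OCOC)ccc(OCOC)c2C1=O
F3 | step 2 | dimethyl 4-methoxy-5,8-bis(methoxymethoxy)naphthalen-1-yl phosphate | COCOc1ccc(OCOC)c2c(OP(=O)(OC)OC)ccc(OC)c12
F4 | step 8 | (1R)-1-[5,8-bis(methoxymethoxy)-1,4-dioxo-1,4-dihydronaphthalen-2-yl]-4-methylpent-3-enyl 3-acetoxy-3-methylbutanoate | CC(=O)OC(C)(C)CC(=O)O[C@H](CC=C(C)C)C1=CC(=O)c2c(OCOC)ccc(OCOC)c2C1=O
A1 | alternative 1 | pentacarbonyl{[2,5-bis(methoxymethoxy)phenyl](methoxy)methylidene}chromium | COC(c1cc(OCOC)ccc1OCOC)=[Cr](=C=O)(=C=O)(=C=O)(=C=O)=C=O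
A2 | alternative 1 | (R)-tert-butyldimethyl[(6-methylhept-5-en-1-yn-3-yl)oxy]silane | CC(C)=CC[C@@H](O[Si](C)(C)C(C)(C)C)C#C
A3 | alternative 1 | 2-[(1R)-1-(tert-butyldimethylsilyloxy)-4-methylpent-3-enyl]-4-methoxy-5,8-bis(methoxymethoxy)naphthalen-1-ol | CC(C)=CC[C@@H](O[Si](C)(C)C(C)(C)C)c1cc(OC)c2c(OCOC)ccc(OCOC)c2c1O
A4 | alternative 2 | 3,6-bis(methoxymethoxy)-2-(trimethylsilyl)phenyl trifluoromethanesulfonate | COCOc1ccc(OCOC)c([Si](C)(C)C)c1OS(=O)(=O)C(F)(F)F
A5 | alternative 2 | (R)-tert-butyl{[1-(furan-3-yl)-4-methylpent-3-enyl]oxy}dimethylsilane | CC(C)=CC[C@@H](O[Si](C)(C)C(C)(C)C)c1ccoc1
A6 | alternative 2 | 2-[(1R)-1-(tert-butyldimethylsilyloxy)-4-methylpent-3-enyl]-5,8-bis(methoxymethoxy)-1,4-epoxy-1,4-dihydronaphthalene (one bridgehead diastereomer drawn) | CC(C)=CC[C@@H](O[Si](C)(C)C(C)(C)C)C1=C[C@H]2O[C@@H]1c1c(OCOC)ccc(OCOC)c12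
A7 | alternative 3 | 1,3-dioxoisoindolin-2-yl (3R)-3-(tert-butyldimethylsilyloxy)-3-(2,5-dimethoxyphenyl)propanoate | O=C(C[C@@H](O[Si](C)(C)C(C)(C)C)c1cc(OC)ccc1OC)ON1C(=O)c2ccccc2C1=O
A8 | alternative 3 | 1-bromo-2-methylprop-1-ene | CC(C)=CBr
A9 | alternative 3 | (R)-tert-butyl[1-(2,5-dimethoxyphenyl)-4-methylpent-3-enyloxy]dimethylsilane | CC(C)=CC[C@@H](O[Si](C)(C)C(C)(C)C)c1cc(OC)ccc1OC
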